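## Retrosynthetic overview

- Kazinol H comes from a protected (2S)-flavan (7-O-acetate, 5'-O-methyl ether) by one thiolate deprotection. That flavan comes from its 3-formyl derivative by loss of the temporary formyl handle.
- Ring C of the 3-formylflavan comes from an achiral benzyl aryl ether carrying an ortho enal. An amine-catalysed, redox-neutral [1,5]-hydride shift moves H from C2–H to C4, and the C2–C3 bond then closes the ring, sets C2 and leaves C4 as CH2.
- Enabling feature: the C2–H bond lies between O1 and ring B, and the pyran oxygen on C4' of ring B is para to C1', so C2 can carry a cation. Ring A holds this C–H and C4 ortho to each other (H–C2–O1–C8a–C4a–C4).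
- The enal comes from three operations: Wittig homologation, an aromatic Claisen shift (O7-prenyl to C6 1,1-dimethylallyl), and Mitsunobu union (O1–C2) of a ring A salicylaldehyde with a ring B benzylic alcohol. The alcohol is made from 6-bromovanillin by propargyl Claisen cyclisation, reduction and Br/Li exchange with prenylation.
- Ring order: rings A and B are bought, ring D (the pyran of the chromene) forms in step 2, and ring C forms in step 9.

Key step: step 9

Assumption: the sense of induction in step 9 follows the usual shielding model of 2-(diarylsilyloxymethyl)pyrrolidine enamines (R catalyst, bond formation at C3 giving 3S, trans closure giving 2S); if the sense is the reverse, the S catalyst is used and nothing else changes.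

## Route

Step 1
Reactants: 1 2-bromo-4-hydroxy-5-methoxybenzaldehyde (6-bromovanillin)
Product: 2 2-bromo-5-methoxy-4-[(2-methylbut-3-yn-2-yl)oxy]benzaldehyde
Conditions: 3-chloro-3-methylbut-1-yne, K2CO3, KI, CuI (cat.), DMF, 65 °C
Reagents that add atoms: 3-chloro-3-methylbut-1-yne, C#CC(C)(C)Cl
Why: Copper-assisted Williamson-type O-alkylation of the only free phenol with a tertiary propargylic chloride is the standard entry to aryl 1,1-dimethylpropargyl ethers, and the formyl group and the aryl bromide are inert to it.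

Step 2
Reactants: 2 2-bromo-5-methoxy-4-[(2-methylbut-3-yn-2-yl)oxy]benzaldehyde
Product: 5 5-bromo-8-methoxy-2,2-dimethyl-2H-chromene-6-carbaldehyde, via allenylphenol 3 (not isolated), via ortho-quinone methide 4 (not isolated)
Conditions: PhNEt2, 190 °C
Reagents that add atoms: none
Why: An aromatic propargyl Claisen rearrangement to C3, the only free ortho position, followed by tautomerisation to 3, a [1,5]-hydrogen shift to 4 and an oxa-6π electrocyclisation closes ring D without touching bromide or aldehyde.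

Step 3
Reactants: 5 5-bromo-8-methoxy-2,2-dimethyl-2H-chromene-6-carbaldehyde
Product: 6 (5-bromo-8-methoxy-2,2-dimethyl-2H-chromen-6-yl)methanol
Conditions: NaBH4, MeOH/THF, 0 °C
Reagents that add atoms: none
Why: Borohydride 1,2-reduction of the aldehyde is chemoselective over the aryl bromide and the chromene alkene.

Step 4
Reactants: 6 (5-bromo-8-methoxy-2,2-dimethyl-2H-chromen-6-yl)methanol
Product: 8 [8-methoxy-2,2-dimethyl-5-(3-methylbut-2-enyl)-2H-chromen-6-yl]methanol, via dilithio species 7 (not isolated)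
Conditions: n-BuLi (2.2 equiv), THF, −78 °C; CuBr·SMe2 (10 mol%), prenyl bromide, −78 to 0 °C; H2O
Reagents that add atoms: prenyl bromide (1-bromo-3-methylbut-2-ene), CC(C)=CCBr
Why: Deprotonation and bromine–lithium exchange give 7, whose aryl carbanion is allylated (copper-catalysed SN2 allylic substitution) at the unhindered primary carbon of prenyl bromide much faster than the lithium alkoxide reacts.

Step 5
Reactants: 9 2,4-dihydroxybenzaldehyde
Product: 10 2-hydroxy-4-[(3-methylbut-2-enyl)oxy]benzaldehyde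
Conditions: prenyl bromide (1.0 equiv), K2CO3 (1.0 equiv), acetone, reflux
Reagents that add atoms: prenyl bromide (1-bromo-3-methylbut-2-ene), CC(C)=CCBr
Why: Williamson etherification is selective for the 4-OH because the 2-OH is held in a hydrogen bond to the formyl group and stays less nucleophilic with one equivalent of weak base.

Step 6
Reactants: 8 [8-methoxy-2,2-dimethyl-5-(3-methylbut-2-enyl)-2H-chromen-6-yl]methanol; 10 2-hydroxy-4-[(3-methylbut-2-enyl)oxy]benzaldehyde
Product: 11 2-{[8-methoxy-2,2-dimethyl-5-(3-methylbut-2-enyl)-2H-chromen-6-yl]methoxy}-4-[(3-methylbut-2-enyl)oxy]benzaldehyde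
Conditions: PPh3, DIAD, THF, 0 °C to rt
Reagents that add atoms: none
Why: The Mitsunobu etherification joins the acidic salicylaldehyde OH to the primary benzylic alcohol under neutral conditions and so forms the O1–C2 bond without a labile electron-rich benzylic halide.

Step 7
Reactants: 11 2-{[8-methoxy-2,2-dimethyl-5-(3-methylbut-2-enyl)-2H-chromen-6-yl]methoxy}-4-[(3-methylbut-2-enyl)oxy]benzaldehyde
Product: 13 4-formyl-5-{[8-methoxy-2,2-dimethyl-5-(3-methylbut-2-enyl)-2H-chromen-6-yl]methoxy}-2-(2-methylbut-3-en-2-yl)phenyl acetate, via Claisen phenol 12 (not isolated)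
Conditions: PhNEt2, 190 °C; cool to rt, then Ac2O, DMAP (cat.)
Reagents that add atoms: acetic anhydride, CC(=O)OC(C)=O
Why: The aromatic Claisen rearrangement ([3,3], allyl inversion) turns the prenyl ether into the 1,1-dimethylallyl group at C5 of the benzaldehyde (later C6), the position para to the 2-alkoxy group that 2-alkoxy-4-prenyloxybenzaldehydes are known to prefer over the crowded C3 between two oxygens, and acetylation of 12 in the same flask protects the phenol and weakens its donor strength for step 9.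

Step 8
Reactants: 13 4-formyl-5-{[8-methoxy-2,2-dimethyl-5-(3-methylbut-2-enyl)-2H-chromen-6-yl]methoxy}-2-(2-methylbut-3-en-2-yl)phenyl acetate
Product: 14 5-{[8-methoxy-2,2-dimethyl-5-(3-methylbut-2-enyl)-2H-chromen-6-yl]methoxy}-2-(2-methylbut-3-en-2-yl)-4-[(E)-3-oxoprop-1-enyl]phenyl acetate
Conditions: Ph3P=CHCHO, toluene, 90 °C
Reagents that add atoms: (triphenylphosphoranylidene)acetaldehyde, O=CC=P(c1ccccc1)(c1ccccc1)c1ccccc1
Why: Wittig olefination with the stabilised formyl ylide gives the E-enal, the aryl acetate and the alkenes being inert to this non-basic ylide.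

Step 9
Reactants: 14 5-{[8-methoxy-2,2-dimethyl-5-(3-methylbut-2-enyl)-2H-chromen-6-yl]methoxy}-2-(2-methylbut-3-en-2-yl)-4-[(E)-3-oxoprop-1-enyl]phenyl acetate
Product: 18 (2S,3S)-3-formyl-2-[8-methoxy-2,2-dimethyl-5-(3-methylbut-2-enyl)-2H-chromen-6-yl]-6-(2-methylbut-3-en-2-yl)-3,4-dihydro-2H-chromen-7-yl acetate, via iminium ion 15 (not isolated), via oxocarbenium enamine 16 (not isolated), via ring-closed iminium ion 17 (not isolated)
Conditions: (R)-2-{bis[3,5-bis(trifluoromethyl)phenyl](trimethylsilyloxy)methyl}pyrrolidine (20 mol%), 2,4-dinitrobenzenesulfonic acid (20 mol%), ClCH2CH2Cl, 50 °C; trans isomer separated by chromatography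
Reagents that add atoms: none
Why: Condensation of 14 with the amine gives iminium ion 15, whose C4 takes one of the two C2 hydrogens as hydride in a through-space [1,5]-transfer (H–C2–O1–C8a–C4a–C4), which turns the acceptor into an enamine nucleophilic at C3 and the donor into the oxocarbenium ion 16; the two termini then join as C2–C3 to give 17, and hydrolysis frees 18 and the catalyst. The closest known reaction type is the internal-redox [1,5]-hydride transfer/ring closure, known for benzyl aryl ethers with ortho alkylidene malonates under Lewis acids (giving chromans) and, under iminium catalysis of enals, for ortho-amino cinnamaldehydes and for cyclic ethers. Ring C closes in a 6-(enolexo)-endo-trig mode. C3 is set by the diaryl(silyloxy)methyl group of the catalyst, which shields one face of the E-enamine, and C2 is set by the half-chair transition state in which the E-oxocarbenium ion places ring B pseudo-equatorial and trans to the C3 substituent. The step needs hydride loss from C2–H only and a C–C closure faster than capture of the cation by the neighbouring prenyl alkene or by water: only C2–H stands in the 1,5-relation to C4 and is made hydridic by O1 and the para oxygen of ring B, the acetate on O7 keeps C4 electrophilic, and the enamine held in the same ion is a far stronger nucleophile than a trisubstituted alkene.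

Step 10
Reactants: 18 (2S,3S)-3-formyl-2-[8-methoxy-2,2-dimethyl-5-(3-methylbut-2-enyl)-2H-chromen-6-yl]-6-(2-methylbut-3-en-2-yl)-3,4-dihydro-2H-chromen-7-yl acetate
Product: 19 (2S)-2-[8-methoxy-2,2-dimethyl-5-(3-methylbut-2-enyl)-2H-chromen-6-yl]-6-(2-methylbut-3-en-2-yl)-3,4-dihydro-2H-chromen-7-yl acetate
Conditions: RhCl(PPh3)3 (1.1 equiv), degassed toluene, 110 °C
Reagents that add atoms: none
Why: Tsuji–Wilkinson decarbonylation (oxidative addition of the formyl C–H bond to monovalent rhodium, CO extrusion, C–H reductive elimination from trivalent rhodium) removes the temporary handle, erases the C3 stereocentre and leaves C2 untouched, while the trisubstituted, cyclic and neopentyl-type alkenes bind the metal poorly.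

Step 11
Reactants: 19 (2S)-2-[8-methoxy-2,2-dimethyl-5-(3-methylbut-2-enyl)-2H-chromen-6-yl]-6-(2-methylbut-3-en-2-yl)-3,4-dihydro-2H-chromen-7-yl acetate
Product: 20 Kazinol H
Conditions: NaSEt (excess), degassed DMF, 110 °C; then dilute aq. HCl to pH 5
Reagents that add atoms: none
Why: Thiolate SN2 dealkylation attacks only the methyl carbon of the aryl methyl ether and thiolysis cleaves the acetate, whereas the other C–O bonds are secondary benzylic, tertiary or aryl, the alkenes are unactivated and C2–H is not acidic, so the configuration is kept.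

## Compound list

1 | 2-bromo-4-hydroxy-5-methoxybenzaldehyde (6-bromovanillin) | O=Cc1cc(OC)c(O)cc1Br | starting material
2 | 2-bromo-5-methoxy-4-[(2-methylbut-3-yn-2-yl)oxy]benzaldehyde | O=Cc1cc(OC)c(OC(C)(C)C#C)cc1Br | intermediate
3 | 2-bromo-4-hydroxy-5-methoxy-3-(3-methylbuta-1,2-dienyl)benzaldehyde (allenylphenol) | O=Cc1cc(OC)c(O)c(C=C=C(C)C)c1Br | intermediate
4 | 2-bromo-5-methoxy-3-(3-methylbut-2-enylidene)-4-oxocyclohexa-1,5-diene-1-carbaldehyde (ortho-quinone methide) | O=CC1=C(Br)C(=CC=C(C)C)C(=O)C(OC)=C1 | intermediate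
5 | 5-bromo-8-methoxy-2,2-dimethyl-2H-chromene-6-carbaldehyde | O=Cc1cc(OC)c2OC(C)(C)C=Cc2c1Br | intermediate
6 | (5-bromo-8-methoxy-2,2-dimethyl-2H-chromen-6-yl)methanol | OCc1cc(OC)c2OC(C)(C)C=Cc2c1Br | intermediate
7 | lithium (5-lithio-8-methoxy-2,2-dimethyl-2H-chromen-6-yl)methanolate (dilithio species) | [Li]OCc1cc(OC)c2OC(C)(C)C=Cc2c1[Li] | intermediate
8 | [8-methoxy-2,2-dimethyl-5-(3-methylbut-2-enyl)-2H-chromen-6-yl]methanol | OCc1cc(OC)c2OC(C)(C)C=Cc2c1CC=C(C)C | intermediate
9 | 2,4-dihydroxybenzaldehyde | O=Cc1ccc(O)cc1O | starting material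
10 | 2-hydroxy-4-[(3-methylbut-2-enyl)oxy]benzaldehyde | O=Cc1ccc(OCC=C(C)C)cc1O | intermediate
11 | 2-{[8-methoxy-2,2-dimethyl-5-(3-methylbut-2-enyl)-2H-chromen-6-yl]methoxy}-4-[(3-methylbut-2-enyl)oxy]benzaldehyde | O=Cc1ccc(OCC=C(C)C)cc1OCc1cc(OC)c2OC(C)(C)C=Cc2c1CC=C(C)C | intermediate
12 | 4-hydroxy-2-{[8-methoxy-2,2-dimethyl-5-(3-methylbut-2-enyl)-2H-chromen-6-yl]methoxy}-5-(2-methylbut-3-en-2-yl)benzaldehyde (Claisen phenol) | O=Cc1cc(C(C)(C)C=C)c(O)cc1OCc1cc(OC)c2OC(C)(C)C=Cc2c1CC=C(C)C | intermediate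
13 | 4-formyl-5-{[8-methoxy-2,2-dimethyl-5-(3-methylbut-2-enyl)-2H-chromen-6-yl]methoxy}-2-(2-methylbut-3-en-2-yl)phenyl acetate | O=Cc1cc(C(C)(C)C=C)c(OC(C)=O)cc1OCc1cc(OC)c2OC(C)(C)C=Cc2c1CC=C(C)C | intermediate
14 | 5-{[8-methoxy-2,2-dimethyl-5-(3-methylbut-2-enyl)-2H-chromen-6-yl]methoxy}-2-(2-methylbut-3-en-2-yl)-4-[(E)-3-oxoprop-1-enyl]phenyl acetate | O=C/C=C/c1cc(C(C)(C)C=C)c(OC(C)=O)cc1OCc1cc(OC)c2OC(C)(C)C=Cc2c1CC=C(C)C | intermediate
15 | iminium ion of 14 with the (R)-pyrrolidine catalyst (cation, sulfonate counter-ion) | C[Si](C)(C)OC([C@H]1CCC[N+]1=C/C=C/c1cc(C(C)(C)C=C)c(OC(C)=O)cc1OCc1cc(OC)c2OC(C)(C)C=Cc2c1CC=C(C)C)(c1cc(C(F)(F)F)cc(C(F)(F)F)c1)c1cc(C(F)(F)F)cc(C(F)(F)F)c1 | intermediate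
16 | oxocarbenium enamine formed by the hydride shift (cation, sulfonate counter-ion) | C[Si](C)(C)OC([C@H]1CCCN1/C=C/Cc1cc(C(C)(C)C=C)c(OC(C)=O)cc1[O+]=Cc1cc(OC)c2OC(C)(C)C=Cc2c1CC=C(C)C)(c1cc(C(F)(F)F)cc(C(F)(F)F)c1)c1cc(C(F)(F)F)cc(C(F)(F)F)c1 | intermediate
17 | ring-closed iminium ion, (2S,3R)-flavan unit (cation, sulfonate counter-ion) | C[Si](C)(C)OC([C@H]1CCC[N+]1=C[C@H]1Cc2cc(C(C)(C)C=C)c(OC(C)=O)cc2O[C@@H]1c1cc(OC)c2OC(C)(C)C=Cc2c1CC=C(C)C)(c1cc(C(F)(F)F)cc(C(F)(F)F)c1)c1cc(C(F)(F)F)cc(C(F)(F)F)c1 | intermediate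
18 | (2S,3S)-3-formyl-2-[8-methoxy-2,2-dimethyl-5-(3-methylbut-2-enyl)-2H-chromen-6-yl]-6-(2-methylbut-3-en-2-yl)-3,4-dihydro-2H-chromen-7-yl acetate (trans) | O=C[C@H]1Cc2cc(C(C)(C)C=C)c(OC(C)=O)cc2O[C@@H]1c1cc(OC)c2OC(C)(C)C=Cc2c1CC=C(C)C | intermediate
19 | (2S)-2-[8-methoxy-2,2-dimethyl-5-(3-methylbut-2-enyl)-2H-chromen-6-yl]-6-(2-methylbut-3-en-2-yl)-3,4-dihydro-2H-chromen-7-yl acetate | C=CC(C)(C)c1cc2c(cc1OC(C)=O)O[C@H](c1cc(OC)c3c(c1CC=C(C)C)C=CC(C)(C)O3)CC2 | intermediate
20 | Kazinol H, (2S)-2-[8-hydroxy-2,2-dimethyl-5-(3-methylbut-2-enyl)-2H-chromen-6-yl]-6-(2-methylbut-3-en-2-yl)-3,4-dihydro-2H-chromen-7-ol | C=CC(C)(C)c1cc2c(cc1O)O[C@H](c1cc(O)c3c(c1CC=C(C)C)C=CC(C)(C)O3)CC2 | target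

## Step count and risks

Total step count: 11. Longest linear sequence: 10 steps (steps 1–4 and 6–11); step 5 runs in parallel.

**Step 9.**
- What may go wrong:
  - Hydride transfer from an aryl ether donor may be too slow at temperatures where the catalyst still controls the faces.
  - A slow closure would let water or the neighbouring prenyl alkene intercept the cation.
  - Incomplete trans selectivity would erode the purity at C2.
- Fallback: it sets out from 8 and 10, comes back at 19, and closes ring C through O1–C2 and C3–C4 by known chemistry.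
  - Alcohol 8 is oxidised with MnO2 to 8-methoxy-2,2-dimethyl-5-(3-methylbut-2-enyl)-2H-chromene-6-carbaldehyde F1.
  - This aldehyde is homologated with Ph3P=CHCHO to (E)-3-[8-methoxy-2,2-dimethyl-5-(3-methylbut-2-enyl)-2H-chromen-6-yl]prop-2-enal F2.
  - Salicylaldehyde 10 and the enal are joined in the amine-catalysed domino oxa-Michael/aldol condensation (diarylprolinol silyl ether of the suitable configuration, benzoic acid, toluene). This gives the (2R)-2-aryl-7-prenyloxy-2H-chromene-3-carbaldehyde F3, which has the same spatial arrangement at C2 as the target; only the descriptor changes with the priorities.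
  - Conjugate transfer hydrogenation of the enal unit uses diethyl 2,6-dimethyl-1,4-dihydropyridine-3,5-dicarboxylate and a catalytic secondary ammonium salt. It leaves isolated alkenes alone and gives the (2S,3S)-7-prenyloxyflavan-3-carbaldehyde F4.
  - RhCl(PPh3)3 removes the formyl group to give the (2S)-7-prenyloxyflavan F5.
  - Heating in PhNEt2 gives the C6-(1,1-dimethylallyl) flavan-7-ol F6, which is acetylated in the same flask to 19.

**Step 10.**
- What may go wrong: β-hydride or β-aryloxide elimination from the secondary alkylrhodium intermediate, or engagement of the vinyl group by a rhodium hydride, may compete with C–H reductive elimination.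
- Fallback: it sets out from 18, comes back at 19, and replaces the metal-mediated step by a radical one.
  - Pinnick oxidation (NaClO2, NaH2PO4, large excess of 2-methylbut-2-ene) gives the (2S,3S)-flavan-3-carboxylic acid F7.
  - DCC coupling with 1-hydroxypyridine-2(1H)-thione gives the thiohydroxamate ester F8.
  - Barton reductive decarboxylation (visible light, t-BuSH, toluene) replaces the carboxyl group by hydrogen. C2 is not involved, because a β-aryloxy radical does not fragment.

**Step 7.**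
- What may go wrong:
  - The prenyl group may migrate to C3.
  - The ortho-(1,1-dimethylallyl)phenol may isomerise further on prolonged heating.
  - The electron-rich benzylic ether may break down at 190 °C.
- Fallback: it sets out from 10, comes back at 13, and moves the sigmatropic step in front of the fragment union, onto a small ring A aldehyde with a small temporary 2-O-substituent.
  - Aldehyde 10 is converted with MOMCl and i-Pr2NEt into 2-(methoxymethoxy)-4-[(3-methylbut-2-enyl)oxy]benzaldehyde F9.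
  - Thermal Claisen rearrangement gives 4-hydroxy-2-(methoxymethoxy)-5-(2-methylbut-3-en-2-yl)benzaldehyde F10.
  - Acetylation gives 4-formyl-5-(methoxymethoxy)-2-(2-methylbut-3-en-2-yl)phenyl acetate F11.
  - ZnBr2 with n-PrSH removes the acetal group to give 4-formyl-5-hydroxy-2-(2-methylbut-3-en-2-yl)phenyl acetate F12.
  - Mitsunobu etherification of this phenol with 8 gives 13.

## Further compounds

F1 | step 9 | 8-methoxy-2,2-dimethyl-5-(3-methylbut-2-enyl)-2H-chromene-6-carbaldehyde | O=Cc1cc(OC)c2OC(C)(C)C=Cc2c1CC=C(C)C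
F2 | step 9 | (E)-3-[8-methoxy-2,2-dimethyl-5-(3-methylbut-2-enyl)-2H-chromen-6-yl]prop-2-enal | O=C/C=C/c1cc(OC)c2OC(C)(C)C=Cc2c1CC=C(C)C
F3 | step 9 | (2R)-2-[8-methoxy-2,2-dimethyl-5-(3-methylbut-2-enyl)-2H-chromen-6-yl]-7-[(3-methylbut-2-enyl)oxy]-2H-chromene-3-carbaldehyde | O=CC1=Cc2ccc(OCC=C(C)C)cc2O[C@@H]1c1cc(OC)c2OC(C)(C)C=Cc2c1CC=C(C)C
F4 | step 9 | (2S,3S)-2-[8-methoxy-2,2-dimethyl-5-(3-methylbut-2-enyl)-2H-chromen-6-yl]-7-[(3-methylbut-2-enyl)oxy]-3,4-dihydro-2H-chromene-3-carbaldehyde | O=C[C@H]1Cc2ccc(OCC=C(C)C)cc2O[C@@H]1c1cc(OC)c2OC(C)(C)C=Cc2c1CC=C(C)C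
F5 | step 9 | (2S)-2-[8-methoxy-2,2-dimethyl-5-(3-methylbut-2-enyl)-2H-chromen-6-yl]-7-[(3-methylbut-2-enyl)oxy]-3,4-dihydro-2H-chromene | CC(C)=CCOc1ccc2c(c1)O[C@H](c1cc(OC)c3c(c1CC=C(C)C)C=CC(C)(C)O3)CC2
F6 | step 9 | (2S)-2-[8-methoxy-2,2-dimethyl-5-(3-methylbut-2-enyl)-2H-chromen-6-yl]-6-(2-methylbut-3-en-2-yl)-3,4-dihydro-2H-chromen-7-ol | C=CC(C)(C)c1cc2c(cc1O)O[C@H](c1cc(OC)c3c(c1CC=C(C)C)C=CC(C)(C)O3)CC2
F7 | step 10 | (2S,3S)-7-acetoxy-2-[8-methoxy-2,2-dimethyl-5-(3-methylbut-2-enyl)-2H-chromen-6-yl]-6-(2-methylbut-3-en-2-yl)-3,4-dihydro-2H-chromene-3-carboxylic acid | OC(=O)[C@H]1Cc2cc(C(C)(C)C=C)c(OC(C)=O)cc2O[C@@H]1c1cc(OC)c2OC(C)(C)C=Cc2c1CC=C(C)C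
F8 | step 10 | 2-thioxopyridin-1(2H)-yl (2S,3S)-7-acetoxy-2-[8-methoxy-2,2-dimethyl-5-(3-methylbut-2-enyl)-2H-chromen-6-yl]-6-(2-methylbut-3-en-2-yl)-3,4-dihydro-2H-chromene-3-carboxylate | S=C1C=CC=CN1OC(=O)[C@H]1Cc2cc(C(C)(C)C=C)c(OC(C)=O)cc2O[C@@H]1c1cc(OC)c2OC(C)(C)C=Cc2c1CC=C(C)C
F9 | step 7 | 2-(methoxymethoxy)-4-[(3-methylbut-2-enyl)oxy]benzaldehyde | O=Cc1ccc(OCC=C(C)C)cc1OCOC
F10 | step 7 | 4-hydroxy-2-(methoxymethoxy)-5-(2-methylbut-3-en-2-yl)benzaldehyde | O=Cc1cc(C(C)(C)C=C)c(O)cc1OCOC
F11 | step 7 | 4-formyl-5-(methoxymethoxy)-2-(2-methylbut-3-en-2-yl)phenyl acetate | O=Cc1cc(C(C)(C)C=C)c(OC(C)=O)cc1OCOC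
F12 | step 7 | 4-formyl-5-hydroxy-2-(2-methylbut-3-en-2-yl)phenyl acetate | O=Cc1cc(C(C)(C)C=C)c(OC(C)=O)cc1O
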